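Core numbering: bicyclo[2.2.2]oct-5-ene-2,3-dione, bridgeheads C1 and C4, side chain on C6, CO2H on C7, aryl on C8.
Enabling feature: the carboxyl carbon on C7 is linked through C7 and bridgehead C1 to dione carbon C2 and points toward that bridge, and C1 also adjoins the chain-bearing alkene carbon C6. The keto acid is therefore the opened form of a five-membered lactone methyl ketal (ring C2–O–C(=O)–C7–C1) that ties a caffeic acid carboxyl to one carbonyl carbon of a 4-substituted o-quinone.
Retrosynthesis: re-close O–C2 as that lactone ketal, cut C1–C7 and C4–C8 (retro-Diels–Alder), cut the C2–O(acyl) bond (retro-Wessely oxidation), then cut the cinnamoyl–O(lactate) ester bond. This leaves caffeic acid, ferulic acid and (R)-danshensu.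
Forward: lactate and ferulate are esterified first, and a trivalent-iodine carboxylate then bonds the caffeate oxygen to the methoxy-bearing ring carbon. On heating, the γ-lactone and the two new six-membered rings of the bicyclooctene close together; aqueous acid reopens the lactone to dione plus acid, and fluoride frees the four phenols.
Stereochemistry: the lactate centre is bought. The ketal carbon is set by a C2-symmetric lactamide-armed aryl-λ3-iodane and relays to C1, C4 and C7 through the short tether and to C8 through the E-alkene. Wrong-face material is a diastereomer and is removed after the cycloaddition.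
Key step: step 9

Assumption: free (R)-danshensu and the (R,R)-iodoarene are taken as catalogue compounds. The (R,R) reagent is taken to give the (6R) ketal, but the sense of induction on this substrate class must be established in a test run, and the (S,S) antipode would replace it unchanged in steps 7–9 if the opposite sense is found.

Step 1
Reactants: 1 caffeic acid
Product: 3 (E)-3-[3,4-bis(tert-butyldimethylsilyloxy)phenyl]prop-2-enoic acid, via silyl ester 2 (not isolated)
Conditions: TBSCl (3.5 equiv), imidazole, DMF, rt; then AcOH–THF–H2O, rt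
Reagents that add atoms: tert-butyldimethylsilyl chloride (TBSCl), CC(C)(C)[Si](C)(C)Cl
Why: Imidazole-promoted silylation caps both phenols and the carboxyl group, and the silyl ester, by far the most labile of the three Si–O bonds, is then hydrolysed selectively by dilute acetic acid while the aryl silyl ethers persist (silyl ether protection with selective silyl ester cleavage).

Step 2
Reactants: 4 (R)-3-(3,4-dihydroxyphenyl)lactic acid (danshensu)
Product: 5 tert-butyl (R)-3-(3,4-dihydroxyphenyl)-2-hydroxypropanoate
Conditions: Cl3CC(=NH)OtBu (2.5 equiv), THF–cyclohexane, rt, no Lewis acid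
Reagents that add atoms: tert-butyl 2,2,2-trichloroacetimidate, CC(C)(C)OC(=N)C(Cl)(Cl)Cl
Why: Trichloroacetimidate esterification: without added Lewis acid only the carboxylic acid is acidic enough to protonate the imidate and capture the tert-butyl cation, so catechol and secondary alcohol stay free, and the base-free medium leaves the (R)-centre untouched.

Step 3
Reactants: 5 tert-butyl (R)-3-(3,4-dihydroxyphenyl)-2-hydroxypropanoate
Product: 6 tert-butyl (R)-3-[3,4-bis(tert-butyldimethylsilyloxy)phenyl]-2-hydroxypropanoate
Conditions: TBSCl (2.1 equiv), imidazole, CH2Cl2–DMF, 0 °C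
Reagents that add atoms: tert-butyldimethylsilyl chloride (TBSCl), CC(C)(C)[Si](C)(C)Cl
Why: Chemoselective silyl ether formation: the phenols react far faster with TBSCl/imidazole at 0 °C than the hindered secondary alcohol that is deactivated by the neighbouring ester, so two equivalents of reagent cap only the catechol.

Step 4
Reactants: 7 ferulic acid
Product: 8 (E)-4-acetoxy-3-methoxycinnamic acid
Conditions: Ac2O, pyridine, rt; aq. HCl work-up
Reagents that add atoms: acetic anhydride, CC(=O)OC(C)=O
Why: Standard pyridine-mediated O-acetylation masks the phenol so that it cannot compete as a nucleophile in the coming esterification, and the aqueous acidic work-up returns the free carboxylic acid.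

Step 5
Reactants: 8 (E)-4-acetoxy-3-methoxycinnamic acid; 6 tert-butyl (R)-3-[3,4-bis(tert-butyldimethylsilyloxy)phenyl]-2-hydroxypropanoate
Product: 9 (R)-1-tert-butoxy-3-[3,4-bis(tert-butyldimethylsilyloxy)phenyl]-1-oxopropan-2-yl (E)-4-acetoxy-3-methoxycinnamate
Conditions: EDC·HCl, DMAP (cat.), CH2Cl2, 0 °C → rt
Reagents that add atoms: none
Why: Steglich esterification: the acid is activated as its O-acylisourea/acylpyridinium and acylates the secondary alcohol at oxygen, so the C–O bond at the lactate centre is never broken and the mild, nearly neutral conditions should not epimerise it.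

Step 6
Reactants: 9 (R)-1-tert-butoxy-3-[3,4-bis(tert-butyldimethylsilyloxy)phenyl]-1-oxopropan-2-yl (E)-4-acetoxy-3-methoxycinnamate
Product: 10 (R)-1-tert-butoxy-3-[3,4-bis(tert-butyldimethylsilyloxy)phenyl]-1-oxopropan-2-yl (E)-ferulate (free 4-OH)
Conditions: pyrrolidine (2 equiv), CH2Cl2, 0 °C
Reagents that add atoms: none
Why: Chemoselective aminolysis: the aryl acetate is a far better acyl donor than the cinnamate, the tert-butyl ester or the Si–O bonds, so pyrrolidine in an aprotic solvent removes only the acetyl group and exposes the single free, guaiacol-type phenol.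

Step 7
Reactants: 11 (R,R)-2-iodo-1,3-bis[1-(mesitylcarbamoyl)ethoxy]benzene
Product: 12 (R,R)-2-(diacetoxy-λ3-iodanyl)-1,3-bis[1-(mesitylcarbamoyl)ethoxy]benzene
Conditions: Selectfluor, AcOH–MeCN (1:3), rt, dark
Reagents that add atoms: acetic acid, CC(=O)O
Why: Oxidation of an aryl iodide to the (diacetoxyiodo)arene with Selectfluor in acetic acid is the established entry to lactate-armed 2,6-dialkoxyaryl-λ3-iodanes and does not touch the stereocentres of the arms.

Step 8
Reactants: 12 (R,R)-2-(diacetoxy-λ3-iodanyl)-1,3-bis[1-(mesitylcarbamoyl)ethoxy]benzene; 3 (E)-3-[3,4-bis(tert-butyldimethylsilyloxy)phenyl]prop-2-enoic acid (2 equiv)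
Product: 13 (R,R)-aryl-λ3-iodane bis[(E)-3,4-bis(tert-butyldimethylsilyloxy)cinnamate]
Conditions: PhCl, 45 °C, 10–15 mbar, repeated co-evaporation, dark; used crude
Reagents that add atoms: none
Why: Carboxylate ligand exchange on a (diacetoxyiodo)arene is an equilibrium that is driven to the bis(acyloxy)iodane by stripping off the more volatile acetic acid under reduced pressure, a standard way to make [bis(acyloxy)iodo]arenes from less volatile acids.

Step 9
Reactants: 13 (R,R)-aryl-λ3-iodane bis[(E)-3,4-bis(tert-butyldimethylsilyloxy)cinnamate] (1.1 equiv); 10 (R)-1-tert-butoxy-3-[3,4-bis(tert-butyldimethylsilyloxy)phenyl]-1-oxopropan-2-yl (E)-ferulate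
Product: 15 lactone-ketal-bridged bicyclo[2.2.2]octenone (1R,2R,4R,7R,8S), via acyloxy masked o-quinone 14 (not isolated)
Conditions: toluene (0.01 M), 4 Å MS, −40 → 0 °C, dark; then 90 °C; chromatography
Reagents that add atoms: none
Why: Proposed new method: the phenol of 10 displaces one caffeate ligand of 13 and the remaining iodine-bound caffeate is passed, inside the chiral pocket held by NH···O=C hydrogen bonds, to the methoxy-bearing ortho carbon as 11 departs, giving the (6R)-6-acyloxy-6-methoxy-2,4-dienone 14 (C1 carbonyl, chain on C4), whose electron-poor diene C2–C5 then adds the tethered aryl-activated cinnamate on heating by forming Cα–C5 and Cβ–C2 in one suprafacial [4+2] event. The closest known reaction types are the Wessely oxidation of 2-methoxyphenols (Pb(OAc)4 or PhI(OAc)2) in the presence of α,β-unsaturated acids followed by intramolecular Diels–Alder reaction to lactone-bridged bicyclo[2.2.2]octenones, and the enantioselective dearomatising spirolactonisation of phenols with lactate-derived aryl-λ3-iodanes; only the reagent-controlled configuration of an intermolecularly formed mixed acyloxy ketal is new. The five-membered lactone (C6, O, C=O, Cα, C5) closes in the fused type 1 mode of a three-atom tether, and the two new six-membered rings (C2–C3–C4–C5–Cα–Cβ and C2–C1–C6–C5–Cα–Cβ) are closed by the same pair of σ bonds. The ketal carbon is set by the iodane, both bridgeheads by the tether, which reaches only the diene face that carries the acyloxy group, Cα by the lactone, which holds its carbonyl syn to the ketone/ketal bridge, and Cβ by the retained E geometry, which places the aryl trans to that carbonyl and syn to the new C=C. Regio-, endo/exo and facial selectivity are needed: the first two are enforced by the tether length and supported by the polarity match between the styrene-type nucleophilic Cα and the δ-electrophilic C5, while any facial leakage becomes a diastereomer because of the resident (R)-lactate and is removed by chromatography of 15. High dilution, an apolar solvent free of fluoroalcohol (associative, iodine-bound transfer) and the acceptor chain on C4 should hold back dienone dimerisation and free phenoxenium pathways.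

Step 10
Reactants: 15 lactone-ketal-bridged bicyclo[2.2.2]octenone
Product: 16 tetra-TBS yunnaneic acid C (2,3-dione diacid)
Conditions: TFA–CH2Cl2–H2O (5:5:1), 0 °C → rt
Reagents that add atoms: water, O
Why: Acid-catalysed hydrolysis of an acylal-type (pseudo-ester) lactone: this lactone is the ester of a hemiketal oxygen next to a ketone and so is far more labile than the cinnamate of the lactate, its opening leaves a methyl hemiketal that loses methanol to give the 1,2-dione, the tert-butyl ester falls by ordinary acidolysis in the same medium, aryl silyl ethers are comparatively acid-tolerant, and without base neither C7 nor the lactate centre can epimerise.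

Step 11
Reactants: 16 tetra-TBS yunnaneic acid C
Product: 17 yunnaneic acid C
Conditions: Et3N·3HF, THF, 0 °C → rt, argon; pH 3 work-up, C18 chromatography (H2O–MeCN, 0.1% HCO2H)
Reagents that add atoms: none
Why: Fluoride-mediated cleavage of the four aryl silyl ethers with a weakly acidic HF source avoids the basic conditions that would endanger the dione, the catechols and the lactate ester; the dione may be handled as its hydrate.

Compound list
1 | caffeic acid, (E)-3-(3,4-dihydroxyphenyl)prop-2-enoic acid | O=C(O)/C=C/c1ccc(O)c(O)c1 | starting material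
2 | tert-butyldimethylsilyl (E)-3-[3,4-bis(tert-butyldimethylsilyloxy)phenyl]prop-2-enoate | CC(C)(C)[Si](C)(C)OC(=O)/C=C/c1ccc(O[Si](C)(C)C(C)(C)C)c(O[Si](C)(C)C(C)(C)C)c1 | intermediate
3 | (E)-3-[3,4-bis(tert-butyldimethylsilyloxy)phenyl]prop-2-enoic acid | O=C(O)/C=C/c1ccc(O[Si](C)(C)C(C)(C)C)c(O[Si](C)(C)C(C)(C)C)c1 | intermediate
4 | (R)-3-(3,4-dihydroxyphenyl)lactic acid (danshensu) | O=C(O)[C@H](O)Cc1ccc(O)c(O)c1 | starting material
5 | tert-butyl (R)-3-(3,4-dihydroxyphenyl)-2-hydroxypropanoate | CC(C)(C)OC(=O)[C@H](O)Cc1ccc(O)c(O)c1 | intermediate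
6 | tert-butyl (R)-3-[3,4-bis(tert-butyldimethylsilyloxy)phenyl]-2-hydroxypropanoate | CC(C)(C)OC(=O)[C@H](O)Cc1ccc(O[Si](C)(C)C(C)(C)C)c(O[Si](C)(C)C(C)(C)C)c1 | intermediate
7 | ferulic acid, (E)-4-hydroxy-3-methoxycinnamic acid | COc1cc(/C=C/C(=O)O)ccc1O | starting material
8 | (E)-4-acetoxy-3-methoxycinnamic acid | COc1cc(/C=C/C(=O)O)ccc1OC(C)=O | intermediate
9 | (R)-1-tert-butoxy-3-[3,4-bis(tert-butyldimethylsilyloxy)phenyl]-1-oxopropan-2-yl (E)-4-acetoxy-3-methoxycinnamate | COc1cc(/C=C/C(=O)O[C@H](Cc2ccc(O[Si](C)(C)C(C)(C)C)c(O[Si](C)(C)C(C)(C)C)c2)C(=O)OC(C)(C)C)ccc1OC(C)=O | intermediate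
10 | (R)-1-tert-butoxy-3-[3,4-bis(tert-butyldimethylsilyloxy)phenyl]-1-oxopropan-2-yl (E)-4-hydroxy-3-methoxycinnamate | COc1cc(/C=C/C(=O)O[C@H](Cc2ccc(O[Si](C)(C)C(C)(C)C)c(O[Si](C)(C)C(C)(C)C)c2)C(=O)OC(C)(C)C)ccc1O | intermediate
11 | (R,R)-2-iodo-1,3-bis[1-(mesitylcarbamoyl)ethoxy]benzene | Ic1c(O[C@H](C)C(=O)Nc2c(C)cc(C)cc2C)cccc1O[C@H](C)C(=O)Nc1c(C)cc(C)cc1C | starting material
12 | (R,R)-2-(diacetoxy-λ3-iodanyl)-1,3-bis[1-(mesitylcarbamoyl)ethoxy]benzene | CC(=O)OI(OC(C)=O)c1c(O[C@H](C)C(=O)Nc2c(C)cc(C)cc2C)cccc1O[C@H](C)C(=O)Nc1c(C)cc(C)cc1C | intermediate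
13 | (R,R)-2-{bis[(E)-3,4-bis(tert-butyldimethylsilyloxy)cinnamoyloxy]-λ3-iodanyl}-1,3-bis[1-(mesitylcarbamoyl)ethoxy]benzene | O=C(/C=C/c1ccc(O[Si](C)(C)C(C)(C)C)c(O[Si](C)(C)C(C)(C)C)c1)OI(OC(=O)/C=C/c1ccc(O[Si](C)(C)C(C)(C)C)c(O[Si](C)(C)C(C)(C)C)c1)c1c(O[C@H](C)C(=O)Nc2c(C)cc(C)cc2C)cccc1O[C@H](C)C(=O)Nc1c(C)cc(C)cc1C | intermediate
14 | (6R)-6-[(E)-3,4-bis(TBSO)cinnamoyloxy]-6-methoxycyclohexa-2,4-dien-1-one carrying at C4 the (E)-acrylate of alcohol 6 | O=C1C=CC(/C=C/C(=O)O[C@H](Cc2ccc(O[Si](C)(C)C(C)(C)C)c(O[Si](C)(C)C(C)(C)C)c2)C(=O)OC(C)(C)C)=C[C@@]1(OC)OC(=O)/C=C/c1ccc(O[Si](C)(C)C(C)(C)C)c(O[Si](C)(C)C(C)(C)C)c1 | intermediate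
15 | (1R,2R,4R,7R,8S)-bicyclo[2.2.2]oct-5-en-3-one lactone ketal: C2 bears OMe (syn to C5=C6) and the lactone O (syn to C7), the lactone C=O sits on C7, 3,4-bis(TBSO)phenyl on C8 (trans to the lactone carbonyl, syn to C5=C6), (E)-acrylate of alcohol 6 on C6 | O=C(/C=C/C1=C[C@H]2C(=O)[C@](OC)(O3)[C@@H]1[C@H](C3=O)[C@H]2c1ccc(O[Si](C)(C)C(C)(C)C)c(O[Si](C)(C)C(C)(C)C)c1)O[C@H](Cc1ccc(O[Si](C)(C)C(C)(C)C)c(O[Si](C)(C)C(C)(C)C)c1)C(=O)OC(C)(C)C | intermediate
16 | tetra-TBS yunnaneic acid C, (1R,4R,7R,8S)-2,3-dione with free C7 and lactate carboxylic acids | O=C(/C=C/C1=C[C@H]2C(=O)C(=O)[C@@H]1[C@H](C(=O)O)[C@H]2c1ccc(O[Si](C)(C)C(C)(C)C)c(O[Si](C)(C)C(C)(C)C)c1)O[C@H](Cc1ccc(O[Si](C)(C)C(C)(C)C)c(O[Si](C)(C)C(C)(C)C)c1)C(=O)O | intermediate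
17 | yunnaneic acid C, (1R,4R,7R,8S) core, (R)-lactate | O=C(/C=C/C1=C[C@H]2C(=O)C(=O)[C@@H]1[C@H](C(=O)O)[C@H]2c1ccc(O)c(O)c1)O[C@H](Cc1ccc(O)c(O)c1)C(=O)O | target

Total step count: 11. Longest linear sequence: 7 steps (from 4: steps 2, 3, 5, 6, 9, 10, 11).

Steps most likely to fail

1. Step 9. The risk is poor facial selectivity in the carboxylate transfer, or ligand exchange at the crowded iodine centre that is slow enough for dienone dimerisation to compete with cyclisation. The fallback uses known chemistry: reagent control is given up and the resident lactate serves for resolution.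
   - It sets out from 10 and 3. A classical Wessely oxidation is run with Pb(OAc)4 that has been pre-equilibrated with an excess of 3 (CH2Cl2, 0 °C, acetic acid stripped off).
   - This should give 14 together with its C6 epimer, the (6S)-dienone F1.
   - Heating the mixture in dilute toluene takes both through the same tether-controlled cycloaddition to 15 and the core-inverted diastereomeric cycloadduct F2.
   - These two differ in their relation to the (R)-lactate and are separated by chromatography or crystallisation. The route is rejoined at 15.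

2. Step 10. The risk is slow opening of the α-keto lactone ketal, so that the acid strength or time required erodes the aryl silyl ethers and gives partial desilylation that complicates purification. The fallback inverts the endgame so that nothing acid-sensitive remains when the lactone is opened.
   - It sets out from 15. Et3N·3HF in THF removes the four silyl groups to give the tetraphenol lactone ketal tert-butyl ester F3, which is purified as a neutral compound.
   - F3 is then treated under argon with TFA–H2O (or 2 M HCl in aqueous dioxane, up to 50 °C), conditions that free catechols tolerate and that may be forced as needed.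
   - Everything formed beside the product is volatile. The route is rejoined at 17, bypassing 16.

3. Step 8. The risk is incomplete ligand exchange, which would allow competing acetate transfer in step 9, or degradation of the iodane during prolonged warm evacuation. The fallback assembles the reagent acetate-free, by condensation instead of equilibrium exchange.
   - It sets out from 12. Brief treatment with aqueous NaOH gives the iodosylarene F4, which is washed free of acetate and dried.
   - F4 is dissolved with two equivalents of 3 in CH2Cl2 over 4 Å molecular sieves (0 °C → rt) and condenses with loss of water only. The route is rejoined at 13.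

Further compounds
F1 | step 9 | (6S)-6-[(E)-3,4-bis(TBSO)cinnamoyloxy]-6-methoxycyclohexa-2,4-dien-1-one carrying at C4 the (E)-acrylate of alcohol 6 (C6 epimer of 14) | O=C1C=CC(/C=C/C(=O)O[C@H](Cc2ccc(O[Si](C)(C)C(C)(C)C)c(O[Si](C)(C)C(C)(C)C)c2)C(=O)OC(C)(C)C)=C[C@]1(OC)OC(=O)/C=C/c1ccc(O[Si](C)(C)C(C)(C)C)c(O[Si](C)(C)C(C)(C)C)c1
F2 | step 9 | (1S,2S,4S,7S,8R)-lactone ketal cycloadduct with (R)-lactate (core-inverted diastereomer of 15) | O=C(/C=C/C1=C[C@@H]2C(=O)[C@@](OC)(O3)[C@H]1[C@@H](C3=O)[C@@H]2c1ccc(O[Si](C)(C)C(C)(C)C)c(O[Si](C)(C)C(C)(C)C)c1)O[C@H](Cc1ccc(O[Si](C)(C)C(C)(C)C)c(O[Si](C)(C)C(C)(C)C)c1)C(=O)OC(C)(C)C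
F3 | step 10 | tetraphenol lactone ketal tert-butyl ester (15 without its four silyl groups) | O=C(/C=C/C1=C[C@H]2C(=O)[C@](OC)(O3)[C@@H]1[C@H](C3=O)[C@H]2c1ccc(O)c(O)c1)O[C@H](Cc1ccc(O)c(O)c1)C(=O)OC(C)(C)C
F4 | step 8 | (R,R)-2-iodosyl-1,3-bis[1-(mesitylcarbamoyl)ethoxy]benzene | O=Ic1c(O[C@H](C)C(=O)Nc2c(C)cc(C)cc2C)cccc1O[C@H](C)C(=O)Nc1c(C)cc(C)cc1C
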